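(The numbers in the tables are simulated for substances that don't exist; noise was put on by code.)

The ratio of target to substrate consumed opened the meeting. The analyst read it at 4.00 min: 0.653 in red, 0.656 in amber, 0.673 in ochre. Across these runs [reagent] differed by a factor of 5.65, at one [substrate]. She took the mean, 0.661, as the selectivity to target, the target held per substrate consumed. A colleague objected that the ratio moves with time: red read 0.518 at 2.00 min. She agreed, and froze it across reagent, not across time.

common to all: substrate 20 mM
- red: reagent 17 mM; run made earlier
- amber: reagent 43 mM; run made earlier
- ochre: reagent 96 mM; run made earlier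
- epsilon: reagent 19.0 mM; time 8.0 min
- alpha: reagent 48.0 mM; time 8.0 min
- theta: reagent 120 mM; time 8.0 min

| run | time / min | intermediate / % | substrate / % | side product / % | target / % |
|---|---|---|---|---|---|
| red | 0.333 | 4.7 | 97.1 | 0 | 0.6 |
| red | 0.667 | 6.7 | 90.9 | 0 | 1.6 |
| red | 1.00 | 8.5 | 87.0 | 1.0 | 3.9 |
| red | 2.00 | 9.9 | 78.0 | 0 | 11.4 |
| red | 4.00 | 7.9 | 67.1 | 3.5 | 21.5 |
| amber | 0.333 | 10.0 | 88.1 | 0.9 | 0.6 |
| amber | 1.00 | 17.4 | 73.1 | 1.9 | 8.3 |
| amber | 2.00 | 18.3 | 56.8 | 2.2 | 20.5 |
| amber | 3.00 | 16.5 | 46.8 | 3.7 | 31.3 |
| amber | 4.00 | 15.0 | 41.0 | 5.1 | 38.7 |
| ochre | 0.333 | 20.2 | 76.7 | 0 | 3.5 |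
| ochre | 0.667 | 28.9 | 62.0 | 1.0 | 8.8 |
| ochre | 1.00 | 30.7 | 52.2 | 2.2 | 16.1 |
| ochre | 2.00 | 27.0 | 34.6 | 3.6 | 35.3 |
| ochre | 4.00 | 19.9 | 20.3 | 4.5 | 53.6 |

(standard deviation of a reading: 0.5 percentage points)

- percentages count the substrate that a species holds: one side product counts as two
- steps that have been proposed: substrate + reagent <-> intermediate; intermediate <-> target + by-product; 2 reagent -> homo dimer; substrate + intermediate -> side product

- which of these there is most of at the end, counted by the substrate in it, epsilon (target / substrate / side product / intermediate)
- which of these there is most of at the end, counted by the substrate in it, alpha (target / substrate / side product / intermediate)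
- which of these there is most of at the end, counted by the substrate in it, theta (target / substrate / side product / intermediate)
- amount of the one of these that there is most of at the end, in percent of the substrate charged, epsilon
- amount of the one of these that there is most of at the end, in percent of the substrate charged, alpha
- amount of the one of these that there is most of at the end, in percent of the substrate charged, theta

She then turned the ratio into a rule. With the ratio held at that mean, target equals substrate when the substrate left stands at 39.8% of the charge, so substrate leads above that line. In ochre, substrate stood below the line at 4.00 min, with 20.3%. In amber it held 41.0% and was still falling. Alpha carries more reagent than amber and goes on to 8.0 min, and theta carries more than ochre, so she expected target to lead in both. For epsilon she took red's last pace, scaled it by the reagent charges and ran it on to 8.0 min. That gave 42.7%, still above the line, so substrate leads.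

The forecast agreed on the leaders but put epsilon's substrate higher, at 50%. It gave substrate in epsilon, target at 54% in alpha and target at 65% in theta. On target it said “it slows as target and by-product build up, so the step reverses”.

The flasks give substrate at 51.0% in epsilon, target at 53.2% in alpha and target at 64.1% in theta.

    substrate + reagent ⇌ intermediate (K = 110 M⁻¹, k = 0.150 M⁻¹ s⁻¹)
    intermediate ⇌ target + by-product (K = 0.0440 M, k = 0.0120 s⁻¹)
    2 reagent → homo dimer (k = 0.0390 M⁻¹ s⁻¹)
    substrate + intermediate → side product (k = 0.0550 M⁻¹ s⁻¹)

At 8.0 min the ratio is 0.715 in epsilon, 0.706 in alpha and 0.716 in theta, above 0.661 but again level across reagent. Theta holds 64.1% of target, and 35.0% without the difference in reagent, its main reason. So reagent moved conversion, not the ratio. Alpha read at 3.0 min is the second case. Amber then held 46.8% of substrate, above 39.8%, so the rule says substrate. The computed flask gives substrate, 44.1% against 33.9% of target, and the two cross at 3.68 min.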